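All constants belong to no real substance; the result is computed.

The 5 questions concern these flasks, which differ in temperature.

    starting material + partner + released group → target + 2 released group (k1 = 18 M⁻² h⁻¹, Ea1 = 66.0 kJ mol⁻¹)
    starting material + partner → target + released group (k2 = 0.0075 M⁻¹ h⁻¹, Ea2 = 66.0 kJ mol⁻¹)
    base + released group ⇌ salt, settled at all times (K3 = 48000 M⁻¹, ΔH3 = −23.0 kJ mol⁻¹)
    released group → by-product carried off (k4 = 0.14 h⁻¹, Ea4 = 91.0 kJ mol⁻¹)
    (constants at 20 °C)

| flask | starting material | partner | base | temperature | time |
|---|---|---|---|---|---|
| green | 0.094 M | 0.0564 M | 0.0282 M | 60 °C | 5.0 d |
| grey | 0.094 M | 0.0564 M | 0.0282 M | 40 °C | 5.0 d |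
| red | 0.094 M | 0.0564 M | 0.0282 M | 20 °C | 5.0 d |
| amber | 0.094 M | 0.0564 M | 0.0282 M | 80 °C | 5.0 d |

- the flask that comes out highest in amount of target, in percent of the starting material charged, or "all alike" when all lie within 1.5 percentage points (green / grey / red / amber / all alike)
- target at the end, in percent of the starting material charged, green
- target at the end, in percent of the starting material charged, grey
- target at the end, in percent of the starting material charged, red
- target at the end, in percent of the starting material charged, amber

- at 20 °C the constants are as listed, elsewhere as the activation energies and enthalpies make them

A quick number needs one test first: how much the catalysis by the released group adds to the plain step. The catalysed step (first line) outruns the plain step (second line) once free released group exceeds 4.17 × 10⁻⁴ M. In red, when salt equals free base, the balance puts free released group at 2.08 × 10⁻⁵ M, which is less than that mark. The catalysed step then adds about 5.00 % to the plain rate. The reckoning here leaves that step out, and since that step makes target as well, the figures below are estimates from the low side.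

Then work with what is left and not with what is made. The plain step takes equal amounts of partner and starting material, so the ratio of partner left to starting material left starts at the charged ratio and falls as the exponential of minus the dose times the difference of the charges. The dose is the rate constant of the plain step times the time, which in red is 0.900 M⁻¹.

In red the ratio falls to 0.580, which means target at 4.75 % of the starting material charged. Amber's plain step runs 100 times as fast, so its dose is 89.6 M⁻¹. Its ratio falls to 0.0207, and target reaches 59.2 %, just under the 60.0 % that partner, the limiting reagent, allows. Green and grey have smaller doses than amber, so the pick here is amber, and this reckoning goes no further for those two.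

The forecast names amber, with green 47.5 % (45.5 % to 49.5 %), grey 21.5 % (20 % to 23 %), red 4.8 % (4.5 % to 5.1 %) and amber 59.2 % (58.5 % to 59.7 %). Its grounds: “The target therefore follows mainly the plain second-order step, boosted slightly.”

The highest flask is amber at 59.2 %, with green at 47.6 %, grey at 21.5 % and red at 4.77 %. After 5.00 d amber holds 1.3 % of its charged partner and 41 % of its starting material. Amber's dose puts the partner left at 1.41 % of its charge. Red's dose carries unchanged to a flask like red but charged with 0.014 M of partner, where the ratio falls to 0.139 and target comes to 1.20 %. That flask stood at 1.20 %.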